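The macrocycle is stitched by two diaryl ether oxygens and two CH2CH2 links, one from ring A to ring D, the other from ring B to ring C, and all four link carbons are benzylic. Each link is traced back to a dibenzylic sulfone, so that a difficult carbocyclisation becomes an easy sulfide ring closure. In one pyrolysis the key step drives two SO2 molecules out of a 22-membered bis-sulfone and joins both benzylic carbon pairs by recombination of tethered radicals, giving the 20-membered ring. The precursor carries both diaryl ethers and both phenols as methyl ethers. Its sulfur bridges are installed one at a time, which fixes the pairing.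

Key step: step 11

Remark: ring A is the hydroxylated ring whose ether oxygen is para to its CH2. Ring B is the meta-disubstituted ring and ring C the para-disubstituted ring. Ring D is the hydroxylated ring whose ether oxygen is meta to its CH2. The target has no stereocentre, and the 20-membered ring is assumed to be conformationally mobile, so no descriptor is needed.

Step 1
Reactants: 1 4-fluoro-3-methoxybenzaldehyde (ring A); 2 3-hydroxybenzyl alcohol (ring B)
Product: 3 4-[3-(hydroxymethyl)phenoxy]-3-methoxybenzaldehyde
Conditions: K2CO3, DMF, 120 °C, N2
Reagents that add atoms: none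
Why: Nucleophilic aromatic substitution (SNAr), in which K2CO3 deprotonates only the phenol of 2, not its benzylic alcohol, and the phenoxide displaces the fluoride of 1 that the para formyl group activates through a Meisenheimer adduct.

Step 2
Reactants: 3 4-[3-(hydroxymethyl)phenoxy]-3-methoxybenzaldehyde
Product: 4 4-[3-(bromomethyl)phenoxy]-3-methoxybenzaldehyde
Conditions: PBr3, CH2Cl2, 0 °C
Reagents that add atoms: phosphorus tribromide BrP(Br)Br
Why: Alcohol-to-bromide exchange with PBr3 (SN2 on the phosphite ester) leaves the aryl aldehyde alone, whereas CBr4/PPh3 is avoided because it would draw the aldehyde into a Corey–Fuchs olefination.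

Step 3
Reactants: 5 methyl 3-hydroxy-4-methoxybenzoate (ring D); 6 4-fluorobenzaldehyde (ring C)
Product: 7 methyl 3-(4-formylphenoxy)-4-methoxybenzoate
Conditions: K2CO3, dry DMF, 120 °C, N2
Reagents that add atoms: none
Why: SNAr again, the phenoxide of 5 attacking the para-formyl-activated fluoride of 6, with dry carbonate base leaving the methyl ester untouched.

Step 4
Reactants: 7 methyl 3-(4-formylphenoxy)-4-methoxybenzoate
Product: 8 methyl 3-[4-(hydroxymethyl)phenoxy]-4-methoxybenzoate
Conditions: NaBH4, MeOH/THF, 0 °C
Reagents that add atoms: none
Why: Chemoselective borohydride reduction, since NaBH4 at 0 °C reduces the aryl aldehyde quickly while the benzoate ester is inert.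

Step 5
Reactants: 8 methyl 3-[4-(hydroxymethyl)phenoxy]-4-methoxybenzoate
Product: 9 methyl 3-{4-[(acetylsulfanyl)methyl]phenoxy}-4-methoxybenzoate
Conditions: AcSH, PPh3, DIAD, THF, 0 °C to rt
Reagents that add atoms: thioacetic acid CC(=O)S
Why: Mitsunobu thioesterification, in which the primary benzylic alcohol is activated as its oxyphosphonium salt and displaced by thioacetate, so the masked thiol is reached in one operation and no ionisable 4-aryloxybenzyl halide has to be handled.

Step 6
Reactants: 4 4-[3-(bromomethyl)phenoxy]-3-methoxybenzaldehyde; 9 methyl 3-{4-[(acetylsulfanyl)methyl]phenoxy}-4-methoxybenzoate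
Product: 11 open-chain thioether methyl 3-[4-({[3-(4-formyl-2-methoxyphenoxy)benzyl]sulfanyl}methyl)phenoxy]-4-methoxybenzoate, via ring C benzylic thiol 10 (not isolated)
Conditions: K2CO3, degassed MeOH/THF, 0 °C to rt, Ar, base added last to the mixture of 4 and 9
Reagents that add atoms: none
Why: Methanolysis of the thioester releases the thiolate of 10 in the presence of bromide 4, so SN2 S-alkylation (thioether synthesis of the Williamson type) outruns disulfide formation, while the non-enolisable aldehyde tolerates carbonate and methanol can only exchange the methyl ester with itself.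

Step 7
Reactants: 11 open-chain thioether aldehyde ester
Product: 12 open-chain thioether diol (ring A CH2OH and ring D CH2OH)
Conditions: LiAlH4, THF, 0 °C to rt; then H2O, aq NaOH
Reagents that add atoms: none
Why: Exhaustive LiAlH4 reduction takes the aldehyde and the ester to the two primary benzylic alcohols in one operation, the thioether and the diaryl ethers being inert to hydride.

Step 8
Reactants: 12 open-chain thioether diol
Product: 13 open-chain thioether bis(bromomethyl) compound
Conditions: PBr3, CH2Cl2, −10 to 0 °C; cold aq NaHCO3 wash, solution dried and used at once without chromatography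
Reagents that add atoms: phosphorus tribromide BrP(Br)Br
Why: Twofold PBr3 bromination of benzylic alcohols, run cold, briefly and in a weakly polar solvent because both bromides sit para to oxygen donors and could otherwise alkylate the weakly nucleophilic dibenzylic sulfur, an equilibrium that is unfavourable in CH2Cl2.

Step 9
Reactants: 13 open-chain thioether bis(bromomethyl) compound
Product: 14 22-membered dithiacyclophane
Conditions: Na2S/Al2O3 added in portions, CH2Cl2/EtOH (9:1), about 2 mM, rt, Ar
Reagents that add atoms: sodium sulfide [Na+].[Na+].[S-2]
Why: Thiacyclophane synthesis by double SN2 displacement with sulfide, in which the supported reagent feeds sulfide slowly into a dilute solution to favour closure of the unstrained 22-membered ring over oligomerisation, and the weakly ionising CH2Cl2-rich medium holds back solvolysis of the electron-rich benzylic bromides.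

Step 10
Reactants: 14 22-membered dithiacyclophane
Product: 15 22-membered bis-sulfone
Conditions: mCPBA (4.5 equiv), CH2Cl2, 0 °C to rt
Reagents that add atoms: 3-chloroperoxybenzoic acid OOC(=O)c1cccc(Cl)c1
Why: Peracid oxidation of sulfides through the sulfoxides to the sulfones, clean here because no alkene, aldehyde or free phenol is present and the two sulfur atoms are the only readily oxidised sites.

Step 11
Reactants: 15 22-membered bis-sulfone
Product: 17 20-membered macrocycle dimethyl ether, via 21-membered monosulfone 16 (not isolated)
Conditions: flash vacuum pyrolysis, quartz tube 550–600 °C, 10^-3 mbar or better, sample sublimed slowly from a heated inlet, product collected in a cold trap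
Reagents that add atoms: none
Why: This is a sulfone pyrolysis, the established ring contraction of thiacyclophane S,S-dioxides: a benzylic C–S bond breaks homolytically, the sulfonyl radical sheds SO2, and the two benzyl radicals left behind are still tied together through the rest of the ring. Radical–radical recombination of the first pair closes the 21-membered monosulfone 16, drawn with the A/D bridge contracted first because its radicals carry para oxygen donors, and the same sequence at the remaining sulfone closes the 20-membered ring of 17; the reverse order leads to the same product. No stereocentre is created. The step needs the right pairing (ring A CH2 with ring D CH2, ring B CH2 with ring C CH2), which is built into 15 because each sulfur was placed between exactly those two carbons, and it needs intramolecular coupling, which the low-pressure gas phase secures by leaving an isolated molecule no partner. Benzyl radicals have no beta hydrogen and so cannot disproportionate, and the unstrained product puts no barrier on recombination. The oven is kept at the low end of the extrusion window because the ArO–CH3 bonds are only moderately stronger than the benzylic C–S bonds and would begin to homolyse at higher temperature.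

Step 12
Reactants: 17 20-membered macrocycle dimethyl ether
Product: 18 target CNP0329842.0
Conditions: BBr3, CH2Cl2, −78 °C to rt; then H2O
Reagents that add atoms: none
Why: Lewis-acid cleavage of aryl methyl ethers, in which BBr3 binds each methoxy oxygen and bromide removes the methyl group by SN2, while the diaryl ether oxygens offer no sp3 carbon for attack and survive.

Compound list
1 | 4-fluoro-3-methoxybenzaldehyde | COc1cc(C=O)ccc1F | starting material
2 | 3-hydroxybenzyl alcohol | OCc1cccc(O)c1 | starting material
3 | 4-[3-(hydroxymethyl)phenoxy]-3-methoxybenzaldehyde | COc1cc(C=O)ccc1Oc1cccc(CO)c1 | intermediate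
4 | 4-[3-(bromomethyl)phenoxy]-3-methoxybenzaldehyde | COc1cc(C=O)ccc1Oc1cccc(CBr)c1 | intermediate
5 | methyl 3-hydroxy-4-methoxybenzoate | COC(=O)c1ccc(OC)c(O)c1 | starting material
6 | 4-fluorobenzaldehyde | O=Cc1ccc(F)cc1 | starting material
7 | methyl 3-(4-formylphenoxy)-4-methoxybenzoate | COC(=O)c1ccc(OC)c(Oc2ccc(C=O)cc2)c1 | intermediate
8 | methyl 3-[4-(hydroxymethyl)phenoxy]-4-methoxybenzoate | COC(=O)c1ccc(OC)c(Oc2ccc(CO)cc2)c1 | intermediate
9 | methyl 3-{4-[(acetylsulfanyl)methyl]phenoxy}-4-methoxybenzoate | COC(=O)c1ccc(OC)c(Oc2ccc(CSC(C)=O)cc2)c1 | intermediate
10 | methyl 4-methoxy-3-[4-(sulfanylmethyl)phenoxy]benzoate, present as its potassium thiolate, not isolated | COC(=O)c1ccc(OC)c(Oc2ccc(CS)cc2)c1 | intermediate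
11 | open-chain thioether, ring B CH2–S–CH2 ring C, with CHO on ring A and CO2Me on ring D | COC(=O)c1ccc(OC)c(Oc2ccc(CSCc3cccc(Oc4ccc(C=O)cc4OC)c3)cc2)c1 | intermediate
12 | open-chain thioether diol, CH2OH on ring A and on ring D | OCc1ccc(OC)c(Oc2ccc(CSCc3cccc(Oc4ccc(CO)cc4OC)c3)cc2)c1 | intermediate
13 | open-chain thioether dibromide, CH2Br on ring A and on ring D | BrCc1ccc(OC)c(Oc2ccc(CSCc3cccc(Oc4ccc(CBr)cc4OC)c3)cc2)c1 | intermediate
14 | 22-membered dithiacyclophane, CH2SCH2 between rings B/C and between rings A/D, both phenols as methyl ethers | COc1cc2ccc1Oc1cccc(c1)CSCc1ccc(cc1)Oc1cc(ccc1OC)CSC2 | intermediate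
15 | 22-membered bis-sulfone, CH2SO2CH2 between rings B/C and between rings A/D | COc1cc2ccc1Oc1cccc(c1)CS(=O)(=O)Cc1ccc(cc1)Oc1cc(ccc1OC)CS(=O)(=O)C2 | intermediate
16 | 21-membered monosulfone, CH2CH2 between rings A/D and CH2SO2CH2 between rings B/C, not isolated | COc1cc2ccc1Oc1cccc(c1)CS(=O)(=O)Cc1ccc(cc1)Oc1cc(ccc1OC)CC2 | intermediate
17 | 20-membered macrocycle dimethyl ether | COc1cc2ccc1Oc1cccc(c1)CCc1ccc(cc1)Oc1cc(ccc1OC)CC2 | intermediate
18 | CNP0329842.0, 20-membered bis(bibenzyl) diphenol | Oc1cc2ccc1Oc1cccc(c1)CCc1ccc(cc1)Oc1cc(ccc1O)CC2 | target

Total step count: 12
Longest linear sequence: 10 steps (steps 3 to 12, from 5 and 6)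

Steps most likely to fail

1. Step 11. The heavy, polar bis-sulfone may char in the inlet before it sublimes. Extrusion may stop after the first SO2. The long-tethered radical pair may also be diverted by intramolecular hydrogen transfer or by O–CH3 homolysis if the oven must be run hotter. The fallback leaves the gas phase and contracts both bridges in solution by ionic chemistry. It sets out from 15. A twofold Ramberg–Bäcklund reaction with in situ alpha-halogenation (KOH/Al2O3, CBr2F2, t-BuOH/CH2Cl2, 0 °C to rt) should pass through the episulfones to the macrocyclic bis-stilbene F1. Its alkene geometry is immaterial and is drawn E,E. Hydrogenation (H2, Pd/C, EtOAc) should then saturate both alkenes and come back to the route at 17.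

2. Step 9. Oligomerisation may compete with the irreversible ring closure, and slow solvolysis of the electron-rich benzylic bromides may cap chain ends during the long reaction. The fallback closes the ring reversibly and needs no dibromide. It sets out from diol 12. A double Mitsunobu reaction (AcSH, PPh3, DIAD, THF) should give the bis(thioacetate) F2. K2CO3 in MeOH/THF at about 1 mM, open to air, should free the dithiol F3 and oxidise it to the 23-membered cyclic disulfide F4. Thiolate–disulfide exchange allows this closure to correct oligomeric errors. Excision of one sulfur atom with P(NEt2)3 in dilute toluene attacks only the S–S bond and should come back to the route at 14.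

3. Step 8. The ionisable benzylic bromides may alkylate the thioether sulfur of a neighbouring or the same molecule. That would lead to sulfonium formation, scrambling of the benzyl groups and decomposition on concentration. The fallback removes the nucleophilicity of sulfur first. It sets out from diol 12. mCPBA (2.2 equiv, CH2Cl2, 0 °C) should give the sulfone diol F5, and PBr3 should convert it into the sulfone dibromide F6, which can be purified and stored. Na2S/Al2O3 under the dilution conditions of step 9 should close the 22-membered sulfide sulfone F7. Oxidation of the remaining sulfide with mCPBA comes back to the route at 15.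

Further compounds
F1 | step 11 | 20-membered macrocyclic bis-stilbene dimethyl ether (drawn E,E) | COc1cc2ccc1Oc1cccc(c1)/C=C/c1ccc(cc1)Oc1cc(ccc1OC)/C=C/2
F2 | step 9 | open-chain thioether bis(thioacetate) | CC(=O)SCc1ccc(OC)c(Oc2ccc(CSCc3cccc(Oc4ccc(CSC(C)=O)cc4OC)c3)cc2)c1
F3 | step 9 | open-chain thioether dithiol | SCc1ccc(OC)c(Oc2ccc(CSCc3cccc(Oc4ccc(CS)cc4OC)c3)cc2)c1
F4 | step 9 | 23-membered cyclic disulfide thioether | COc1cc2ccc1Oc1cccc(c1)CSCc1ccc(cc1)Oc1cc(ccc1OC)CSSC2
F5 | step 8 | open-chain sulfone diol | OCc1ccc(OC)c(Oc2ccc(CS(=O)(=O)Cc3cccc(Oc4ccc(CO)cc4OC)c3)cc2)c1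
F6 | step 8 | open-chain sulfone dibromide | BrCc1ccc(OC)c(Oc2ccc(CS(=O)(=O)Cc3cccc(Oc4ccc(CBr)cc4OC)c3)cc2)c1
F7 | step 8 | 22-membered sulfide sulfone macrocycle | COc1cc2ccc1Oc1cccc(c1)CS(=O)(=O)Cc1ccc(cc1)Oc1cc(ccc1OC)CSC2
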